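The constants were chosen freely; the result is computed.

Slowness is the cost in this chemistry: partner decomposes on its own with a half-life of 2.24 min while it waits for the catalyst. Substrate binds free catalyst to give catalyst intermediate A, partner attacks that to give catalyst intermediate B, B sheds the released group and becomes catalyst intermediate C, and C gives product and free catalyst.

    substrate + free catalyst → catalyst intermediate A (k1 = 37 L mol⁻¹ s⁻¹)
    partner + catalyst intermediate A → catalyst intermediate B (k2 = 23 L mol⁻¹ s⁻¹)
    catalyst intermediate B → released group + catalyst intermediate C (k3 = 67 s⁻¹)
    catalyst intermediate C → free catalyst + product (k4 = 1.3 s⁻¹)
    partner → decomposed reagent (k5 = 0.0052 s⁻¹)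

| setting | north | north-west | south | east |
|---|---|---|---|---|
| substrate | 0.10 M | 0.10 M (fed, over 10 min) | 0.10 M | 0.10 M (fed, over 1.0 min) |
| partner | 0.120 M (fed, over 10 min) | 0.120 M | 0.120 M | 0.120 M |
| free catalyst | 0.26 mM | 0.26 mM | 0.26 mM | 0.26 mM |
| time | 50 min | 50 min | 50 min | 50 min |
| remark | all else is in the flask from the start; the feed brings no volume worth counting | all else is in the flask from the start; the feed brings no volume worth counting | everything together at the start | all else is in the flask from the start; the feed brings no volume worth counting |

1. the flask that comes out highest in amount of product, in percent of the substrate charged, or "all alike" when all lie within 1.5 percentage points (north / north-west / south / east / all alike)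
2. product at the end, in percent of the substrate charged, north
3. product at the end, in percent of the substrate charged, north-west
4. product at the end, in percent of the substrate charged, south
5. product at the end, in percent of the substrate charged, east

*What fraction of the partner charge can become product?*

Partner has two exits, onto intermediate A or into decomposed reagent. Both scale with partner, so the split depends on where the catalyst stands, not on how much partner there is. With the catalyst entirely as intermediate A, the resting state, the exits run at 0.359 min⁻¹ and 0.31 min⁻¹, which gives a ceiling of 53.5% of the partner.

*But does the catalyst sit in A?*

Not entirely. Freeze substrate at its charge: each turn spends 1.04 s outside A, plus the wait in A, which shortens as partner rises. A's fraction of the catalyst is that wait's fraction of the turn.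

*South at the start?*

Partner stands at its full charge, so the wait is 0.362 s, A holds 25.8% of the catalyst, and the share reaching the cycle is 22.9%. It climbs as partner falls.

*North?*

Feed balanced against both exits holds partner near 14.9% of its charge. The wait becomes 2.43 s, and A holds 70.0% of the catalyst. So the frozen share, the part of the partner charge that reaches the catalyst at that fed level, is 44.6%. That is more than south's opening share, but south's share climbs during its run, so this pair of numbers does not rank the two flasks. For north I commit to product at 53.5% of the substrate charge.

*Your level assumed A at full strength, and you then found less. Isn't that a weak spot?*

Yes. The true level stands higher, which lowers the share, while the run-out after the feed raises it. I accept both errors.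

The forecast gives north, with north 52% (48% to 56%), north-west 27% (24% to 30%), south 41% (38% to 44%) and east 39.5% (36.5% to 42.5%), on this ground: “The yield is set by how much partner reaches the cycle before it decays.”

The flasks give north as highest: north 52.8%, north-west 26.3%, south 40.0%, east 38.0%.

In north at 6.81 min, partner's half-life on the path to intermediate B is 3.0 min, longer than the 2.2 min on the path to decomposed reagent. The share read there is 42.3%, against my frozen 44.6%.

Take north with 0.17 M of substrate instead. The frozen share of 44.6% of the partner comes to 31.5% of this larger charge. The computed flask gives 32.0%, with 67.8% of its substrate left.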